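If a catalyst turns over in two steps in series, one taking up starting material and one taking up coupling partner, then the time of a turn is a sum, and a ratio of rates shows how that sum splits. Two chemists dispute whether these flasks are that simple.

| flask | starting material | coupling partner | free catalyst | time |
|---|---|---|---|---|
| gamma | 0.120 M | 0.300 M | 2.40 × 10⁻⁴ M |  |
| delta | 0.0600 M | 0.240 M | 2.40 × 10⁻⁴ M |  |
| eta | 0.120 M | 0.600 M | 2.40 × 10⁻⁴ M |  |
| zeta | 0.120 M | 1.90 M | 2.40 × 10⁻⁴ M | 19 min |

| run | time / min | [target] / M |
|---|---|---|
| gamma run | 3.2 | 0.0090 |
| gamma run | 6.3 | 0.0149 |
| gamma run | 9.5 | 0.0203 |
| gamma run | 13 | 0.0236 |
| gamma run | 16 | 0.0240 |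
| gamma run | 19 | 0.0252 |
| delta run | 3.2 | 0.0055 |
| delta run | 6.3 | 0.0104 |
| delta run | 9.5 | 0.0138 |
| delta run | 13 | 0.0141 |
| delta run | 16 | 0.0164 |
| delta run | 19 | 0.0165 |
| eta run | 3.2 | 0.0106 |
| eta run | 6.3 | 0.0201 |
| eta run | 9.5 | 0.0249 |
| eta run | 13 | 0.0285 |
| eta run | 16 | 0.0309 |
| eta run | 19 | 0.0322 |

(each reading ± 6 × 10⁻⁴ M)

- Overall: starting material + coupling partner -> target, with free catalyst as catalyst.
- Constant volume, constant temperature.
- Bound and free are read together.
- An order is taken over about fifteen percent of the charge, up and down.

- apparent order in [starting material] of the starting rate, round the charge of the gamma run (the rate where two percent of its starting material have turned into target) (one fixed amount of target, the same in the runs compared)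
- apparent order in [coupling partner] of the starting rate, round the charge of the gamma run (the rate where two percent of its starting material have turned into target)
- target in the zeta run at 19 min, as a share of the starting material charged

The second chemist adds up the first two readings of each run and divides one sum by another at the same clocks, so that time drops out of the comparison. Those readings put the eta run at 1.28 times the gamma run and the delta run at 0.665 times it, and each ratio carries the scatter of its readings.

The second chemist holds to the series. Going from gamma to eta doubles c(coupling partner), which cuts the partner's part of the turn to half and leaves the other part alone. The ratio of 1.28 then gives 0.443. This number is the partner's share, the fraction of one catalyst turn at the gamma charge spent on the step with coupling partner. In a series it is also the local order in coupling partner, and the remainder, 0.557, is the order in starting material. The delta run, corrected for its partner with the same share, reads 0.436, so this chemist commits to about that.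

For zeta, the partner's part shrinks to 0.158 of its gamma length, so the rate is 1.60 times gamma's. Late readings seem to follow early ones: the eta run reads 1.28 times the gamma run at 19 min, close to 1.28. Scaling gamma's last reading therefore gives 33.5 %.

The first chemist made the forecast and reads the flattening otherwise: “So the catalyst is apparently dying, or being inhibited”. The forecast gives 0.7 (0.45 to 1) in starting material, 0.4 (0.2 to 0.65) in coupling partner, and 30 % (24 % to 36 %) for zeta. That order in starting material is higher than the second chemist's, and that zeta share is lower.

The simulation gives an order of 0.40 in starting material, 0.50 in coupling partner, and 29.7 % in the zeta run at 19 min.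

    free catalyst + starting material → loaded catalyst + by-product (386.4 M⁻¹ min⁻¹)
    loaded catalyst + coupling partner → target + free catalyst (94.20 M⁻¹ min⁻¹)
    2 starting material ⇌ idle substrate dimer, settled at all times (6.580 M⁻¹)
    target → decomposed product (0.08040 min⁻¹)

The series view takes the orders: the partner's share of 0.443 lies beside the order 0.50, and the two orders sum to 0.900, as near a ping-pong cycle of free catalyst and loaded catalyst. The first chemist keeps the zeta run: the forecast's 30 % stands beside 29.7 %, and the scaled share stands at 33.5 %. The step from target to decomposed product costs the zeta run 33 percentage points: taken away, it lifts that run at 19 min from 29.7 % to 62.8 %.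

The readings come from a simulation from invented constants; scatter was added.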